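**Retrosynthetic overview**

- Target ⇐ its hexa-O-benzyl ether (hydrogenolysis) ⇐ a bis(2H-chromene) by twofold hydroboration–oxidation; the two C2 centres relay C3 of both units and C4 of the upper unit.
- Bis(2H-chromene) ⇐ an acyclic bis(allylic alcohol) bisphenol: one chiral Brønsted-acid-catalysed twofold dehydrative cyclisation closes both pyran rings (ring C of each flavan unit) together and sets both C2 centres.
- Bis(allylic alcohol) ⇐ aryllithium of the central catechol ring (from its C–Br) + a 2'-hydroxychalcone (makes the C4–aryl bond of the upper unit); the lower arm is a reduced 2'-hydroxychalcone.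
- Both chalcones ⇐ one acetophenone (ring A of both units) + 3,4-bis(benzyloxy)benzaldehyde or its 6-bromo derivative (Claisen–Schmidt).
- Ring order: all five benzene rings are bought; the two pyran rings are formed last and at the same time.

The enantiomer of the acid catalyst that gives the (2S,2'S) series is used in step 6.

**Step 1**
Reactants: 1 3,4-bis(benzyloxy)benzaldehyde
Product: 2 4,5-bis(benzyloxy)-2-bromobenzaldehyde
Conditions: Br2, NaOAc, AcOH, rt
Reagents that add atoms: bromine, BrBr
Why: Electrophilic aromatic bromination goes to the one open position para to a benzyloxy group (C6, ortho to the formyl group), as with veratraldehyde; no stereocentre is formed.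

**Step 2**
Reactants: 2 4,5-bis(benzyloxy)-2-bromobenzaldehyde; 3 1-[4-(benzyloxy)-2-hydroxyphenyl]ethan-1-one
Product: 4 (E)-1-[4-(benzyloxy)-2-hydroxyphenyl]-3-[4,5-bis(benzyloxy)-2-bromophenyl]prop-2-en-1-one
Conditions: KOH, EtOH/H2O, rt; aq. HCl work-up
Reagents that add atoms: none
Why: Claisen–Schmidt (crossed aldol) condensation of a methyl ketone with a non-enolisable aldehyde; dehydration gives the conjugated E-enone.

**Step 3**
Reactants: 4 (E)-1-[4-(benzyloxy)-2-hydroxyphenyl]-3-[4,5-bis(benzyloxy)-2-bromophenyl]prop-2-en-1-one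
Product: 5 (E)-1-[4-(benzyloxy)-2-hydroxyphenyl]-3-[4,5-bis(benzyloxy)-2-bromophenyl]prop-2-en-1-ol (racemic)
Conditions: NaBH4, CeCl3·7H2O, THF/MeOH, −40 → 0 °C; aq. NaHCO3; used crude
Reagents that add atoms: none
Why: Luche 1,2-reduction of the enone leaves the alkene and the aryl bromide alone; the new carbinol centre is left racemic because it becomes sp2 again in step 6, and the base-buffered work-up keeps this acid-labile alcohol from cyclising early.

**Step 4**
Reactants: 3 1-[4-(benzyloxy)-2-hydroxyphenyl]ethan-1-one; 1 3,4-bis(benzyloxy)benzaldehyde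
Product: 6 (E)-1-[4-(benzyloxy)-2-hydroxyphenyl]-3-[3,4-bis(benzyloxy)phenyl]prop-2-en-1-one
Conditions: KOH, EtOH/H2O, rt; aq. HCl work-up
Reagents that add atoms: none
Why: Claisen–Schmidt condensation as in step 2, giving the E-2'-hydroxychalcone.

**Step 5**
Reactants: 5 (E)-1-[4-(benzyloxy)-2-hydroxyphenyl]-3-[4,5-bis(benzyloxy)-2-bromophenyl]prop-2-en-1-ol; 6 (E)-1-[4-(benzyloxy)-2-hydroxyphenyl]-3-[3,4-bis(benzyloxy)phenyl]prop-2-en-1-one
Product: 9 bis(allylic alcohol) bisphenol, via aryllithium 7 (not isolated), via lithium phenoxide 8 (not isolated)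
Conditions: 5, n-BuLi (3.05 equiv), THF, −78 °C; then 8 [from 6 (1.5 equiv), LiN(SiMe3)2, THF, −78 °C], −78 → −20 °C; H2O, pH 8
Reagents that add atoms: none
Why: After both OH groups are deprotonated, bromine–lithium exchange is faster than any attack on the alkene, and the hard aryllithium adds 1,2 to the lithium-chelated enone carbonyl (organolithium carbonyl addition); the new tertiary carbinol centre is uncontrolled but is erased in step 6.

**Step 6**
Reactants: 9 bis(allylic alcohol) bisphenol
Product: 11 (2S,2'S)-bis(2H-chromene), via mono-chromene 10 (not isolated)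
Conditions: 3,3'-bis(2,4,6-triisopropylphenyl)-BINOL N-triflylphosphoramide (10 mol%; the antipode that gives 11), toluene/CH2Cl2, 4 Å MS, −78 → −45 °C; Et3N quench
Reagents that add atoms: none
Why: Proposed new method: the acid ionises each doubly benzylic allylic alcohol (the tertiary one first) to an allyl cation/vinylogous o-quinone methide that stays ion-paired and hydrogen-bonded through the phenolic OH to the chiral phosphoramide anion, so the phenol oxygen closes onto one face of the aryl-bearing terminus (intramolecular asymmetric allylic substitution, formally an oxa-6π ring closure) and sets C2 of each ring as S, the same event and the same sense in both arms; the closest known reaction is the chiral N-triflylphosphoramide-catalysed cyclisation of tertiary 2-(1-hydroxy-1,3-diarylallyl)phenols to 2,4-diaryl-2H-chromenes, of which the upper arm is a direct case and the secondary lower arm and the twofold use are the extension.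

**Step 7**
Reactants: 11 (2S,2'S)-bis(2H-chromene)
Product: 13 hexa-O-benzyl ether of the target, via bis-alkylborane 12 (not isolated)
Conditions: BH3·SMe2, THF, 0 °C → rt; then NaOH, H2O2, 0 °C → rt
Reagents that add atoms: hydrogen peroxide, OO
Why: Brown hydroboration–oxidation puts boron on C3 of each styrene-type C3=C4 bond (positive charge at benzylic C4 is stabilised by the para 7-benzyloxy group) from the face anti to the neighbouring C2 aryl group, the syn-delivered hydrogen at C4 of the upper unit leaves the central aryl trans to C3–B, and oxidation with retention gives the 2,3-trans (upper unit also 3,4-trans) alcohols, so C3, C3' and C4 are set by the two C2 centres.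

**Step 8**
Reactants: 13 hexa-O-benzyl ether of the target
Product: 14 target
Conditions: H2 (1 atm), Pd(OH)2/C, THF/MeOH, rt
Reagents that add atoms: none
Why: Catalytic hydrogenolysis removes the six aryl benzyl ethers, while the C2–O1 ring ethers, the C4–aryl bond and all five stereocentres are untouched under these mild conditions, as in the debenzylation of benzylated flavan-3-ol oligomers.

**Compound list**

1 | 3,4-bis(benzyloxy)benzaldehyde | O=Cc1ccc(OCc2ccccc2)c(OCc2ccccc2)c1 | starting material
2 | 4,5-bis(benzyloxy)-2-bromobenzaldehyde | O=Cc1cc(OCc2ccccc2)c(OCc2ccccc2)cc1Br | intermediate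
3 | 1-[4-(benzyloxy)-2-hydroxyphenyl]ethan-1-one | CC(=O)c1ccc(OCc2ccccc2)cc1O | starting material
4 | (E)-1-[4-(benzyloxy)-2-hydroxyphenyl]-3-[4,5-bis(benzyloxy)-2-bromophenyl]prop-2-en-1-one | O=C(/C=C/c1cc(OCc2ccccc2)c(OCc2ccccc2)cc1Br)c1ccc(OCc2ccccc2)cc1O | intermediate
5 | (E)-1-[4-(benzyloxy)-2-hydroxyphenyl]-3-[4,5-bis(benzyloxy)-2-bromophenyl]prop-2-en-1-ol, racemic at C1 | OC(/C=C/c1cc(OCc2ccccc2)c(OCc2ccccc2)cc1Br)c1ccc(OCc2ccccc2)cc1O | intermediate
6 | (E)-1-[4-(benzyloxy)-2-hydroxyphenyl]-3-[3,4-bis(benzyloxy)phenyl]prop-2-en-1-one | O=C(/C=C/c1ccc(OCc2ccccc2)c(OCc2ccccc2)c1)c1ccc(OCc2ccccc2)cc1O | intermediate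
7 | trilithio derivative of 5: C–Li in place of C–Br, both OH groups as OLi | [Li]OC(/C=C/c1cc(OCc2ccccc2)c(OCc2ccccc2)cc1[Li])c1ccc(OCc2ccccc2)cc1O[Li] | intermediate
8 | lithium 5-(benzyloxy)-2-[(E)-3-[3,4-bis(benzyloxy)phenyl]prop-2-enoyl]phenolate (lithium phenoxide of 6) | [Li]Oc1cc(OCc2ccccc2)ccc1C(=O)/C=C/c1ccc(OCc2ccccc2)c(OCc2ccccc2)c1 | intermediate
9 | (E)-1-[4-(benzyloxy)-2-hydroxyphenyl]-3-{4,5-bis(benzyloxy)-2-[(E)-1-[4-(benzyloxy)-2-hydroxyphenyl]-3-[3,4-bis(benzyloxy)phenyl]-1-hydroxyprop-2-en-1-yl]phenyl}prop-2-en-1-ol, mixture of diastereomers at the two carbinol centres | OC(/C=C/c1cc(OCc2ccccc2)c(OCc2ccccc2)cc1C(O)(/C=C/c1ccc(OCc2ccccc2)c(OCc2ccccc2)c1)c1ccc(OCc2ccccc2)cc1O)c1ccc(OCc2ccccc2)cc1O | intermediate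
10 | (E)-1-[4-(benzyloxy)-2-hydroxyphenyl]-3-{4,5-bis(benzyloxy)-2-[(2S)-7-(benzyloxy)-2-[3,4-bis(benzyloxy)phenyl]-2H-chromen-4-yl]phenyl}prop-2-en-1-ol (upper ring closed, lower arm still open) | OC(/C=C/c1cc(OCc2ccccc2)c(OCc2ccccc2)cc1C1=C[C@@H](c2ccc(OCc3ccccc3)c(OCc3ccccc3)c2)Oc2cc(OCc3ccccc3)ccc12)c1ccc(OCc2ccccc2)cc1O | intermediate
11 | (2S)-7-(benzyloxy)-2-[3,4-bis(benzyloxy)phenyl]-4-{4,5-bis(benzyloxy)-2-[(2S)-7-(benzyloxy)-2H-chromen-2-yl]phenyl}-2H-chromene | C(c1ccccc1)Oc1ccc2c(c1)O[C@H](c1cc(OCc3ccccc3)c(OCc3ccccc3)cc1C1=C[C@@H](c3ccc(OCc4ccccc4)c(OCc4ccccc4)c3)Oc3cc(OCc4ccccc4)ccc13)C=C2 | intermediate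
12 | 3,3'-bis(dihydroboryl) adduct of 11: BH2 on C3 of each chroman ring trans to the C2 aryl group, upper C4–H cis to boron (13 with BH2 in place of each OH) | C(c1ccccc1)Oc1ccc2c(c1)O[C@H](c1cc(OCc3ccccc3)c(OCc3ccccc3)cc1[C@@H]1c3ccc(OCc4ccccc4)cc3O[C@H](c3ccc(OCc4ccccc4)c(OCc4ccccc4)c3)[C@H]1B)[C@@H](B)C2 | intermediate
13 | (2R,3S,4R)-7-(benzyloxy)-2-[3,4-bis(benzyloxy)phenyl]-4-{4,5-bis(benzyloxy)-2-[(2R,3S)-7-(benzyloxy)-3-hydroxy-3,4-dihydro-2H-chromen-2-yl]phenyl}-3,4-dihydro-2H-chromen-3-ol | C(c1ccccc1)Oc1ccc2c(c1)O[C@H](c1cc(OCc3ccccc3)c(OCc3ccccc3)cc1[C@@H]1c3ccc(OCc4ccccc4)cc3O[C@H](c3ccc(OCc4ccccc4)c(OCc4ccccc4)c3)[C@H]1O)[C@@H](O)C2 | intermediate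
14 | (2R,3S,4R)-2-(3,4-dihydroxyphenyl)-4-{2-[(2R,3S)-3,7-dihydroxy-3,4-dihydro-2H-chromen-2-yl]-4,5-dihydroxyphenyl}-3,4-dihydro-2H-chromene-3,7-diol (both units 2,3-trans, upper unit 3,4-trans) | Oc1ccc2c(c1)O[C@H](c1cc(O)c(O)cc1[C@@H]1c3ccc(O)cc3O[C@H](c3ccc(O)c(O)c3)[C@H]1O)[C@@H](O)C2 | target

**Step count and risks**

Total steps: 8. Longest linear sequence: 7 steps (1 → 2 → 4 → 5 → 9 → 11 → 13 → 14; step 4 is the side branch).

Steps most likely to fail:

Step 6 is the main risk. The secondary lower arm has no direct precedent with this catalyst class, so its enantioselectivity or even its sense may differ from that of the upper arm. The electron-rich 2-aryl-2H-chromenes can also re-ionise at C2 and racemise if the acid is not quenched cold. The fallback sets out from 9 and comes back at 11. Compound 9 is treated with 1,1'-carbonyldiimidazole and catalytic DBU in CH2Cl2, which ties each phenol oxygen to its neighbouring carbinol oxygen and gives the bis(cyclic carbonate) F1. F1 is then exposed to Pd2(dba)3 and the trans-DACH-phenyl bisphosphine ligand (the antipode that leads to the 2S,2'S series) in THF at 0 °C. Zerovalent palladium ionises each allylic carbonate, CO2 is lost, and each π-allylpalladium phenoxide can only close at the aryl-bearing terminus to the six-membered ring. Both pyran rings still form in one operation, now under ligand control at a neutral pH where the product cannot re-ionise.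

Step 5 may suffer from conjugate addition or low conversion, because a hindered aryllithium meets a ketone deactivated by its ortho phenoxide. The fallback sets out from 1 and 5 and comes back at 9, and it builds the carbinol from the other side. Aldehyde 1 is homologated with diethyl [2-[methoxy(methyl)amino]-2-oxoethyl]phosphonate and NaH (Horner–Wadsworth–Emmons) to the Weinreb amide F2. Aryllithium 7, made from 5 as before, is acylated by F2 and stops cleanly at the enone F3. F3 is deprotonated at both OH groups with LiN(SiMe3)2 and then takes up, in a 1,2 sense, the dilithiated phenol F4, which is made from commercial 2-bromo-5-(benzyloxy)phenol and two equivalents of n-BuLi. This gives 9 from an unhindered nucleophile and a ketone without an ortho phenoxide.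

Step 7 may give ring-opened phenols by β-alkoxy elimination of the C3 boranes, or may be slow at the trisubstituted upper alkene. The fallback sets out from 11 and comes back at 13. A copper-catalysed protoboration (CuCl, Xantphos, NaOtBu, bis(pinacolato)diboron, MeOH, THF, rt) adds a copper–boryl species syn across each C3=C4 bond, with boron on C3 anti to the C2 aryl group, and protonates the benzylic C–Cu bond with retention. This gives the robust bis(pinacol boronate) F5, which is oxidised with NaBO3·4H2O in THF/H2O to 13 with the same configuration as in the borane route.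

**Further compounds**

F1 | step 6 | bis(cyclic carbonate) of 9: each phenol oxygen and the adjacent carbinol oxygen joined through C=O as a 4H-1,3-benzodioxin-2-one | O=C1Oc2cc(OCc3ccccc3)ccc2C(/C=C/c2cc(OCc3ccccc3)c(OCc3ccccc3)cc2C2(/C=C/c3ccc(OCc4ccccc4)c(OCc4ccccc4)c3)OC(=O)Oc3cc(OCc4ccccc4)ccc23)O1
F2 | step 5 | (E)-3-[3,4-bis(benzyloxy)phenyl]-N-methoxy-N-methylprop-2-enamide | CON(C)C(=O)/C=C/c1ccc(OCc2ccccc2)c(OCc2ccccc2)c1
F3 | step 5 | (E)-1-{4,5-bis(benzyloxy)-2-[(E)-3-[4-(benzyloxy)-2-hydroxyphenyl]-3-hydroxyprop-1-en-1-yl]phenyl}-3-[3,4-bis(benzyloxy)phenyl]prop-2-en-1-one | OC(/C=C/c1cc(OCc2ccccc2)c(OCc2ccccc2)cc1C(=O)/C=C/c1ccc(OCc2ccccc2)c(OCc2ccccc2)c1)c1ccc(OCc2ccccc2)cc1O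
F4 | step 5 | lithium 5-(benzyloxy)-2-lithiophenolate | [Li]Oc1cc(OCc2ccccc2)ccc1[Li]
F5 | step 7 | 3,3'-bis(pinacol boronate) corresponding to 13 (Bpin in place of each 3-OH, same spatial arrangement) | C(c1ccccc1)Oc1ccc2c(c1)O[C@H](c1cc(OCc3ccccc3)c(OCc3ccccc3)cc1[C@@H]1c3ccc(OCc4ccccc4)cc3O[C@H](c3ccc(OCc4ccccc4)c(OCc4ccccc4)c3)[C@H]1B5OC(C)(C)C(C)(C)O5)[C@@H](B5OC(C)(C)C(C)(C)O5)C2
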